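**Plan**
- The retrosynthesis cuts one bond of the target: the ester C(acyl)–O3 bond between the syringoyl carbonyl and the flavan. No C–C bond and no ring is made.
- The acyl group is carried as its 1-O-β-D-glucose ester, which is cut in turn at the anomeric C1–O bond into a benzyl-protected glucosyl trichloroacetimidate and 4-O-benzylsyringic acid.
- Forward: syringic acid is benzylated, joined to the protected sugar with inversion at C1, debenzylated, and the free acyl glucose is used by an acyltransferase to esterify O3 of unprotected (−)-epicatechin.
- Enabling feature: O3 on ring C is the only aliphatic (secondary, axial) hydroxyl; the other four (O5 and O7 on ring A, O3' and O4' on ring B) are phenols. The tea-leaf galloyltransferase acylates this oxygen in its native reaction, and syringate is gallate with O3 and O5 of the acyl ring methylated.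
- Stereochemistry: C2 (R) and C3 (R) come unchanged from (−)-epicatechin. The β-anomeric centre of the donor is set by SN2-type inversion of the α-imidate and leaves with the glucose.

Key step: step 5

Assumption: the benzyl-protected sugar lactol and the flavan-3-ol are bought as single enantiomers, and the tea-leaf acyltransferase is available as a recombinant preparation.

**Step 1**
Reactants: 1 syringic acid (4-hydroxy-3,5-dimethoxybenzoic acid)
Product: 3 4-O-benzylsyringic acid (4-benzyloxy-3,5-dimethoxybenzoic acid), via benzyl 4-benzyloxy-3,5-dimethoxybenzoate 2 (not isolated)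
Conditions: BnBr (2.5 equiv), K2CO3, DMF, 60 °C; filter; then 2 M NaOH aq, MeOH, 70 °C; then HCl to pH 2
Reagents that add atoms: benzyl bromide, BrCc1ccccc1; sodium hydroxide, [Na+].[OH-]
Why: Williamson O-benzylation of the carboxylate and of the hindered 4-phenoxide gives the benzyl ester benzyl ether, and saponification then cleaves only the ester by acyl–oxygen fission (the hydroxide oxygen becoming the acid OH) while the aryl benzyl ether stays, so the phenol is masked for the sugar coupling and no stereocentre is involved.

**Step 2**
Reactants: 4 2,3,4,6-tetra-O-benzyl-D-glucopyranose (free anomeric OH, anomeric mixture)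
Product: 5 2,3,4,6-tetra-O-benzyl-α-D-glucopyranosyl trichloroacetimidate
Conditions: Cl3CCN (5 equiv), DBU (1,8-diazabicyclo[5.4.0]undec-7-ene, 0.1 equiv), CH2Cl2, 0 °C to rt
Reagents that add atoms: trichloroacetonitrile, N#CC(Cl)(Cl)Cl
Why: Base-catalysed addition of the anomeric alkoxide to the nitrile (Schmidt trichloroacetimidate formation) is reversible with DBU, so the mixture should converge on the axial α-imidate favoured by the anomeric effect, which defines C1 as α for the inversion that follows.

**Step 3**
Reactants: 5 2,3,4,6-tetra-O-benzyl-α-D-glucopyranosyl trichloroacetimidate; 3 4-O-benzylsyringic acid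
Product: 6 2,3,4,6-tetra-O-benzyl-1-O-(4-O-benzylsyringoyl)-β-D-glucopyranose
Conditions: 3 (1.2 equiv), 4 Å molecular sieves, CH2Cl2, rt, no added promoter
Reagents that add atoms: none
Why: In this Schmidt glycosyl ester synthesis the carboxylic acid protonates the imidate nitrogen and its carboxylate displaces trichloroacetamide from C1 within the tight ion pair with inversion, so the α-imidate should give the equatorial β-ester without a participating group at O2, and the ester, not being a glycosyl donor without promoter, should not anomerise.

**Step 4**
Reactants: 6 2,3,4,6-tetra-O-benzyl-1-O-(4-O-benzylsyringoyl)-β-D-glucopyranose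
Product: 7 1-O-syringoyl-β-D-glucopyranose (1-O-(4-hydroxy-3,5-dimethoxybenzoyl)-β-D-glucopyranose)
Conditions: H2 (1 atm), 10% Pd/C, THF–MeOH, rt
Reagents that add atoms: none
Why: Catalytic hydrogenolysis over palladium on carbon cleaves the four alkyl benzyl ethers and the aryl benzyl ether at neutral pH, where the non-benzylic anomeric ester should neither migrate to O2 nor solvolyse, so the β-configuration at C1 and the aryl methyl ethers are kept.

**Step 5**
Reactants: 7 1-O-syringoyl-β-D-glucopyranose; 8 (−)-epicatechin ((2R,3R)-2-(3,4-dihydroxyphenyl)chromane-3,5,7-triol)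
Product: 9 (2R,3R)-2-(3,4-dihydroxyphenyl)-5,7-dihydroxychroman-3-yl 4-hydroxy-3,5-dimethoxybenzoate, the target
Conditions: tea-leaf epicatechin:1-O-galloyl-β-D-glucose O-galloyltransferase (serine carboxypeptidase-like acyltransferase, recombinant), 7 (3 equiv), citrate–phosphate buffer pH 5.5, ascorbic acid, 30 °C; C18 reversed-phase chromatography
Reagents that add atoms: none
Why: Proposed new method: the serine of the Ser–His–Asp triad attacks the anomeric ester carbonyl of 7, an activated ester because its leaving group is a hemiacetal oxygen, to give a syringoyl-serine enzyme ester and free glucose, and O3 of 8 held in the acceptor pocket then attacks this acyl-enzyme to release 9. The closest known reaction is the same enzyme's transfer of a galloyl group from 1-O-galloyl-β-D-glucose to O3 of epicatechin; a 3,5-dimethoxy-4-hydroxybenzoyl glucose has not been shown as its donor, although the sinapoylglucose-dependent transferases of the same fold carry this very aryl pattern through an acyl-serine. No ring closes and no stereocentre is created: the new bond is O3–C(acyl), so C2 and C3 keep the (2R,3R) configuration of 8. The step needs chemoselectivity for the single secondary alcohol O3 over the phenols O5, O7, O3' and O4' and over the 4-OH of the donor, and this rests on the acceptor pocket, which places the axial O3 of the 2,3-cis flavan next to the acyl-serine as in the native reaction, not on intrinsic nucleophilicity. Excess 7 should offset competing hydrolysis of the acyl-enzyme, and pH 5.5 with ascorbate should keep the catechol from autoxidation and C2 from epimerising.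

**Compound list**
1 | syringic acid (4-hydroxy-3,5-dimethoxybenzoic acid) | COc1cc(C(=O)O)cc(OC)c1O | starting material
2 | benzyl 4-benzyloxy-3,5-dimethoxybenzoate | COc1cc(C(=O)OCc2ccccc2)cc(OC)c1OCc1ccccc1 | intermediate (not isolated)
3 | 4-O-benzylsyringic acid (4-benzyloxy-3,5-dimethoxybenzoic acid) | COc1cc(C(=O)O)cc(OC)c1OCc1ccccc1 | intermediate
4 | 2,3,4,6-tetra-O-benzyl-D-glucopyranose (anomeric mixture) | OC1O[C@H](COCc2ccccc2)[C@@H](OCc2ccccc2)[C@H](OCc2ccccc2)[C@H]1OCc1ccccc1 | starting material
5 | 2,3,4,6-tetra-O-benzyl-α-D-glucopyranosyl trichloroacetimidate | N=C(O[C@H]1O[C@H](COCc2ccccc2)[C@@H](OCc2ccccc2)[C@H](OCc2ccccc2)[C@H]1OCc1ccccc1)C(Cl)(Cl)Cl | intermediate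
6 | 2,3,4,6-tetra-O-benzyl-1-O-(4-O-benzylsyringoyl)-β-D-glucopyranose | COc1cc(C(=O)O[C@@H]2O[C@H](COCc3ccccc3)[C@@H](OCc3ccccc3)[C@H](OCc3ccccc3)[C@H]2OCc2ccccc2)cc(OC)c1OCc1ccccc1 | intermediate
7 | 1-O-syringoyl-β-D-glucopyranose | COc1cc(C(=O)O[C@@H]2O[C@H](CO)[C@@H](O)[C@H](O)[C@H]2O)cc(OC)c1O | intermediate
8 | (−)-epicatechin, (2R,3R) | O[C@@H]1Cc2c(O)cc(O)cc2O[C@@H]1c1ccc(O)c(O)c1 | starting material
9 | (2R,3R)-2-(3,4-dihydroxyphenyl)-5,7-dihydroxychroman-3-yl 4-hydroxy-3,5-dimethoxybenzoate | COc1cc(C(=O)O[C@@H]2Cc3c(O)cc(O)cc3O[C@@H]2c2ccc(O)c(O)c2)cc(OC)c1O | target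

**Count**
Total steps: 5. Longest linear sequence: 4 steps (1 → 3 → 6 → 7 → 9, or 4 → 5 → 6 → 7 → 9).

**Steps most likely to fail**

Step 5. The donor site may fail to bind or turn over the doubly O-methylated acyl glucose, so that no acyl-serine forms, or water may capture the acyl-enzyme faster than O3 does, so that the donor is only hydrolysed. The fallback uses known chemistry, sets out from 8 (with acid 3 from step 1) and comes back at 9. The four phenols of 8 are benzylated (BnBr, K2CO3, DMF, 0 °C to rt) to give 5,7,3',4'-tetra-O-benzyl-(−)-epicatechin F1. Its one remaining hydroxyl, O3, is esterified with 3 under Steglich conditions (EDC·HCl, 4-dimethylaminopyridine, CH2Cl2) to give the benzyl-protected target F2. Hydrogenolysis (H2, Pd(OH)2/C, THF–MeOH) then removes the five benzyl groups and gives 9. Selectivity for O3 then comes from protection of every phenol.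

Step 3. β-Selectivity may erode through ionisation to an oxocarbenium ion pair with return from the α-face, and the imidate may be hydrolysed back to the lactol by traces of water.

Step 4. The five-fold debenzylation may stall at partly benzylated stages, and during long exposure the syringoyl group may migrate from O1 to O2 or the anomeric ester may solvolyse. The fallback avoids protecting groups altogether, sets out from 1 and comes back at 7. Free acid 1 is glucosylated in buffer at pH 7 and 30 °C with UDP-α-D-glucose by an ester-forming UDP-glucosyltransferase of the UGT84A family, a class of plant enzymes that make 1-O-acyl-β-D-glucoses from hydroxybenzoic acids. Transfer occurs with inversion at C1 and should give the β-ester 7 directly. No new compound arises on this path: none F0.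

**Further compounds**
F1 | step 5 | 5,7,3',4'-tetra-O-benzyl-(−)-epicatechin | O[C@@H]1Cc2c(OCc3ccccc3)cc(OCc3ccccc3)cc2O[C@@H]1c1ccc(OCc2ccccc2)c(OCc2ccccc2)c1
F2 | step 5 | benzyl-protected target (5,7,3',4'-tetra-O-benzyl, 4-O−benzylsyringoyl) | COc1cc(C(=O)O[C@@H]2Cc3c(OCc4ccccc4)cc(OCc4ccccc4)cc3O[C@@H]2c2ccc(OCc3ccccc3)c(OCc3ccccc3)c2)cc(OC)c1OCc1ccccc1
F0 | step 4 | none | none
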